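**Retrosynthetic overview**
1. The target is traced back to its tris(triisopropylsilyl) ether, desilylated last. Rings A and B are bought (2,4,6-trihydroxybenzaldehyde, 3,4-dihydroxyacetophenone); ring C is the only ring formed.
2. Ring C comes from an achiral 2-(1-arylethenyloxy)benzaldehyde by enantioselective intramolecular alkene hydroacylation, which forms C3–C4 and creates the C2 stereocentre in one isomerisation.
3. Enabling feature: O1 of ring C is bonded to C8a of ring A, ortho to the carbon that bears the C4 carbonyl, and to C2, which carries ring B and one H. C2=C3 can therefore be an enol ether and C4 an aldehyde, and adding the C4–H across C2=C3 gives the flavanone.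
4. The aldehyde enol ether comes from the ring A phenol and a ring B 1-iodoalkene by copper-catalysed O-vinylation (O1–C2 bond). The iodoalkene comes from the acetophenone by 4-O-prenylation, 3-O-silylation and Barton iodination.

Key step: step 7

Assumption: the target is the (2S)-flavanone that the SMILES encodes; the sense of induction of the bisphosphine in step 7 cannot be predicted with certainty, so the DTBM-SEGPHOS enantiomer would be chosen, after a first run, to deliver the (2S) product.

Step 1
Reactants: 1 3,4-dihydroxyacetophenone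
Product: 2 1-[3-hydroxy-4-(3-methylbut-2-enyloxy)phenyl]ethanone
Conditions: prenyl bromide (1.05 equiv), KHCO3, DMF, 40 °C
Reagents that add atoms: prenyl bromide (1-bromo-3-methylbut-2-ene), CC(C)=CCBr
Why: Williamson O-alkylation (SN2); the 4-OH, para to the acetyl group, is the more acidic phenol, so the weak base should ionise only it and the prenyl group should go to O4 alone.

Step 2
Reactants: 2 1-[3-hydroxy-4-(3-methylbut-2-enyloxy)phenyl]ethanone
Product: 3 1-[4-(3-methylbut-2-enyloxy)-3-(triisopropylsilyloxy)phenyl]ethanone
Conditions: TIPSCl, imidazole, DMF, rt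
Reagents that add atoms: triisopropylsilyl chloride (TIPSCl), CC(C)[Si](Cl)(C(C)C)C(C)C
Why: Imidazole-promoted silylation of a phenol should cap the 3-OH as a bulky aryl silyl ether that tolerates the bases and metals used later and is removed by fluoride at the end.

Step 3
Reactants: 3 1-[4-(3-methylbut-2-enyloxy)-3-(triisopropylsilyloxy)phenyl]ethanone
Product: 4 (E)-hydrazone of ketone 3
Conditions: N2H4·H2O (excess), Et3N, EtOH, 80 °C, argon
Reagents that add atoms: hydrazine (as hydrate), NN
Why: Condensation of a ketone with hydrazine to the hydrazone; excess hydrazine and exclusion of air should suppress azine formation and diimide reduction of the prenyl alkene.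

Step 4
Reactants: 4 (E)-hydrazone of ketone 3
Product: 6 4-(1-iodoethenyl)-1-(3-methylbut-2-enyloxy)-2-(triisopropylsilyloxy)benzene, via diazoalkane 5 (not isolated)
Conditions: I2, 1,1,3,3-tetramethylguanidine (excess), THF, 0 °C to rt
Reagents that add atoms: iodine, II
Why: Barton vinyl iodide synthesis: iodine oxidises the hydrazone to the diazoalkane, which is iodinated at carbon, loses N2 and then a methyl proton to give the 1-iodoalkene, while the excess guanidine base keeps the medium non-acidic for the prenyl ether.

Step 5
Reactants: 7 2,4,6-trihydroxybenzaldehyde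
Product: 8 2-hydroxy-4,6-bis(triisopropylsilyloxy)benzaldehyde
Conditions: TIPSCl (2.1 equiv), imidazole, DMF, 0 °C to rt
Reagents that add atoms: triisopropylsilyl chloride (TIPSCl), CC(C)[Si](Cl)(C(C)C)C(C)C
Why: Silylation of phenols: the 4-OH and one of the two equivalent ortho OH groups should react, while the last OH stays free because it is held in a hydrogen bond to the aldehyde oxygen.

Step 6
Reactants: 8 2-hydroxy-4,6-bis(triisopropylsilyloxy)benzaldehyde, 6 4-(1-iodoethenyl)-1-(3-methylbut-2-enyloxy)-2-(triisopropylsilyloxy)benzene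
Product: 9 2-({1-[4-(3-methylbut-2-enyloxy)-3-(triisopropylsilyloxy)phenyl]ethenyl}oxy)-4,6-bis(triisopropylsilyloxy)benzaldehyde
Conditions: CuI (10 mol%), N,N-dimethylglycine hydrochloride (30 mol%), Cs2CO3, 1,4-dioxane, 60 °C
Reagents that add atoms: none
Why: Ullmann-type copper-catalysed C–O coupling of a phenol with a vinyl iodide (oxidative addition of the C–I bond to a copper phenoxide, then C–O reductive elimination) should join O1 to C2 with the 1,1-disubstituted alkene intact, the mild temperature sparing the aryl silyl ethers.

Step 7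
Reactants: 9 2-({1-[4-(3-methylbut-2-enyloxy)-3-(triisopropylsilyloxy)phenyl]ethenyl}oxy)-4,6-bis(triisopropylsilyloxy)benzaldehyde
Product: 10 (2S)-2-[4-(3-methylbut-2-enyloxy)-3-(triisopropylsilyloxy)phenyl]-5,7-bis(triisopropylsilyloxy)-2,3-dihydro-4H-chromen-4-one
Conditions: [Rh(cod)Cl]2 (2.5 mol%), DTBM-SEGPHOS (5 mol%, the enantiomer that gives the (2S)-flavanone), NaB[3,5-(CF3)2C6H3]4 (5 mol%), 1,4-dioxane, 80 °C, argon
Reagents that add atoms: none
Why: Proposed new method: the cationic bisphosphine complex of monovalent rhodium should insert into the aldehyde C–H bond to give an acyl hydride of trivalent rhodium, the tethered enol ether C=C then inserts into Rh–H with hydride going to C2 (the carbon bearing O1 and ring B) and rhodium to the terminal CH2, and C–C reductive elimination from the seven-membered acyl alkyl rhodacycle forms the C3–C4 bond. The closest known reactions are the rhodium-catalysed enantioselective intramolecular hydroacylations of ortho-allylbenzaldehydes with 1,1-disubstituted alkenes to 3-substituted tetralones and of N-vinylindole-2-carbaldehydes to β-substituted cyclic ketones; new here is that the alkene is an aryl 1-arylvinyl ether and the product a chroman-4-one. Ring C closes in the 6-endo-trig mode, the acyl carbon bonding to the terminal alkene carbon. The only new stereocentre, C2, is set under catalyst control: the chiral bisphosphine selects the enantiotopic face of the alkene to which the hydride is delivered. The step needs endo regioselectivity and chemoselectivity over decarbonylation and over the prenyl alkene: the 1,1-disubstitution makes the exo path (tertiary alkyl rhodium, quaternary carbon, five-membered ring) unfavourable, the O1 donor polarises the alkene so that hydride goes to C2, the short ortho tether should make insertion faster than CO extrusion, and the trisubstituted prenyl alkene binds rhodium poorly.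

Step 8
Reactants: 10 (2S)-2-[4-(3-methylbut-2-enyloxy)-3-(triisopropylsilyloxy)phenyl]-5,7-bis(triisopropylsilyloxy)-2,3-dihydro-4H-chromen-4-one
Product: 11 Monotesone A, (2S)-5,7-dihydroxy-2-[3-hydroxy-4-(3-methylbut-2-enyloxy)phenyl]-2,3-dihydro-4H-chromen-4-one
Conditions: TBAF (3.5 equiv), AcOH (3.5 equiv), THF, 0 °C
Reagents that add atoms: none
Why: Fluoride cleavage of the three aryl silyl ethers (strong Si–F bond); acetic acid protonates the phenoxides at once, which should suppress base-induced ring opening of the flavanone to the chalcone (the path that would racemise C2), and the prenyl ether is inert.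

**Compound list**
1 | 3,4-dihydroxyacetophenone | CC(=O)c1ccc(O)c(O)c1 | starting material
2 | 1-[3-hydroxy-4-(3-methylbut-2-enyloxy)phenyl]ethanone | CC(=O)c1ccc(OCC=C(C)C)c(O)c1 | intermediate
3 | 1-[4-(3-methylbut-2-enyloxy)-3-(triisopropylsilyloxy)phenyl]ethanone | CC(=O)c1ccc(OCC=C(C)C)c(O[Si](C(C)C)(C(C)C)C(C)C)c1 | intermediate
4 | (E)-hydrazone of ketone 3 | N/N=C(\C)c1ccc(OCC=C(C)C)c(O[Si](C(C)C)(C(C)C)C(C)C)c1 | intermediate
5 | 4-(1-diazoethyl)-1-(3-methylbut-2-enyloxy)-2-(triisopropylsilyloxy)benzene | CC(=[N+]=[N-])c1ccc(OCC=C(C)C)c(O[Si](C(C)C)(C(C)C)C(C)C)c1 | intermediate (not isolated)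
6 | 4-(1-iodoethenyl)-1-(3-methylbut-2-enyloxy)-2-(triisopropylsilyloxy)benzene | C=C(I)c1ccc(OCC=C(C)C)c(O[Si](C(C)C)(C(C)C)C(C)C)c1 | intermediate
7 | 2,4,6-trihydroxybenzaldehyde | O=Cc1c(O)cc(O)cc1O | starting material
8 | 2-hydroxy-4,6-bis(triisopropylsilyloxy)benzaldehyde | O=Cc1c(O)cc(O[Si](C(C)C)(C(C)C)C(C)C)cc1O[Si](C(C)C)(C(C)C)C(C)C | intermediate
9 | 2-({1-[4-(3-methylbut-2-enyloxy)-3-(triisopropylsilyloxy)phenyl]ethenyl}oxy)-4,6-bis(triisopropylsilyloxy)benzaldehyde | O=Cc1c(OC(=C)c2ccc(OCC=C(C)C)c(O[Si](C(C)C)(C(C)C)C(C)C)c2)cc(O[Si](C(C)C)(C(C)C)C(C)C)cc1O[Si](C(C)C)(C(C)C)C(C)C | intermediate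
10 | (2S)-2-[4-(3-methylbut-2-enyloxy)-3-(triisopropylsilyloxy)phenyl]-5,7-bis(triisopropylsilyloxy)-2,3-dihydro-4H-chromen-4-one | CC(C)=CCOc1ccc([C@@H]2CC(=O)c3c(O[Si](C(C)C)(C(C)C)C(C)C)cc(O[Si](C(C)C)(C(C)C)C(C)C)cc3O2)cc1O[Si](C(C)C)(C(C)C)C(C)C | intermediate
11 | Monotesone A, (2S)-5,7-dihydroxy-2-[3-hydroxy-4-(3-methylbut-2-enyloxy)phenyl]-2,3-dihydro-4H-chromen-4-one | CC(C)=CCOc1ccc([C@@H]2CC(=O)c3c(O)cc(O)cc3O2)cc1O | target

**Step count and risks**

Total step count: 8. Longest linear sequence: 7 (steps 1, 2, 3, 4, 6, 7, 8); step 5 is a one-step side branch that joins at step 6.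

Steps most likely to fail:

First, step 7 (proposed new method). What may go wrong: slow oxidative addition of the electron-rich, doubly ortho-substituted aldehyde C–H bond; decarbonylation of the acyl rhodium hydride, which ties up the catalyst as a carbonyl complex; hydride delivery with the wrong regiochemistry; or weak discrimination between the alkene faces. The fallback uses known chemistry, sets out from ketone 3 and phenol 8 and comes back at flavanone 10. Ketone 3 is converted with TMSOTf and Et3N into the trimethylsilyl enol ether F1. NBS in THF at −78 °C brominates F1 at the enol carbon, faster than the prenyl alkene, to the α-bromo ketone F2. Corey–Bakshi–Shibata reduction ((S)-2-methyl-CBS-oxazaborolidine, catecholborane, toluene, −78 °C, a borane that spares the prenyl alkene) should give the (S)-bromohydrin F3. Mitsunobu etherification with 8 (PPh3, DIAD, toluene, 0 °C) inverts the carbinol carbon to the (R)-bromo ether F4, which already holds C2 in the spatial arrangement of the target. An N-heterocyclic-carbene-catalysed intramolecular alkylation of the aldehyde (thiazolium precatalyst, DBU, toluene) then closes the ring: the Breslow intermediate displaces the primary bromide, a known closure of 2-(2-halo- or 2-sulfonyloxyethoxy)benzaldehydes to chroman-4-ones. This forms the same C3–C4 bond and gives 10 without touching the stereocentre.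

Second, step 6. What may go wrong: dehydroiodination of iodoalkene 6 to the arylalkyne, loss of silyl groups to carbonate, and sluggish coupling because the hindered, hydrogen-bonded phenoxide binds copper as a chelate. The fallback sets out from ketone 3 and phenol 8 and comes back at enol ether 9. The α-bromo ketone F2, made from 3 through silyl enol ether F1 as above, is reduced with NaBH4 (MeOH, 0 °C) to the racemic bromohydrin F5. Mitsunobu etherification with 8 gives the racemic bromo ether F6. E2 dehydrobromination with KOtBu (THF, 0 °C), in which the only β-hydrogen is the benzylic one, should give 9. The O1–C2 bond is thus made at an sp3 carbon, without copper, carbonate or a vinyl halide, and the alkene is introduced afterwards.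

Third, step 4. What may go wrong: incomplete elimination to the iodoalkene, azine formation from the hydrazone, reversible uptake of iodine by the prenyl alkene and partial loss of the aryl silyl ether on the way through the hydrazone. The fallback sets out from ketone 3 and comes back at enol ether 9. Deprotonation with KHMDS and trapping with PhNTf2 (THF, −78 °C) gives the enol triflate F7. C–O coupling of F7 with phenol 8 under zerovalent palladium catalysis (Pd2(dba)3, 2-(di-tert-butylphosphino)biphenyl, K3PO4, toluene, 80 °C) gives 9 directly. The hydrazone, the iodoalkene and the copper step are all bypassed.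

**Further compounds**
F1 | step 7 | trimethyl({1-[4-(3-methylbut-2-enyloxy)-3-(triisopropylsilyloxy)phenyl]ethenyl}oxy)silane | C=C(O[Si](C)(C)C)c1ccc(OCC=C(C)C)c(O[Si](C(C)C)(C(C)C)C(C)C)c1
F2 | step 7 | 2-bromo-1-[4-(3-methylbut-2-enyloxy)-3-(triisopropylsilyloxy)phenyl]ethanone | O=C(CBr)c1ccc(OCC=C(C)C)c(O[Si](C(C)C)(C(C)C)C(C)C)c1
F3 | step 7 | (1S)-2-bromo-1-[4-(3-methylbut-2-enyloxy)-3-(triisopropylsilyloxy)phenyl]ethanol | O[C@H](CBr)c1ccc(OCC=C(C)C)c(O[Si](C(C)C)(C(C)C)C(C)C)c1
F4 | step 7 | 2-{(1R)-2-bromo-1-[4-(3-methylbut-2-enyloxy)-3-(triisopropylsilyloxy)phenyl]ethoxy}-4,6-bis(triisopropylsilyloxy)benzaldehyde | O=Cc1c(O[C@@H](CBr)c2ccc(OCC=C(C)C)c(O[Si](C(C)C)(C(C)C)C(C)C)c2)cc(O[Si](C(C)C)(C(C)C)C(C)C)cc1O[Si](C(C)C)(C(C)C)C(C)C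
F5 | step 6 | racemic 2-bromo-1-[4-(3-methylbut-2-enyloxy)-3-(triisopropylsilyloxy)phenyl]ethanol | OC(CBr)c1ccc(OCC=C(C)C)c(O[Si](C(C)C)(C(C)C)C(C)C)c1
F6 | step 6 | racemic 2-{2-bromo-1-[4-(3-methylbut-2-enyloxy)-3-(triisopropylsilyloxy)phenyl]ethoxy}-4,6-bis(triisopropylsilyloxy)benzaldehyde | O=Cc1c(OC(CBr)c2ccc(OCC=C(C)C)c(O[Si](C(C)C)(C(C)C)C(C)C)c2)cc(O[Si](C(C)C)(C(C)C)C(C)C)cc1O[Si](C(C)C)(C(C)C)C(C)C
F7 | step 4 | 1-[4-(3-methylbut-2-enyloxy)-3-(triisopropylsilyloxy)phenyl]ethenyl trifluoromethanesulfonate | C=C(OS(=O)(=O)C(F)(F)F)c1ccc(OCC=C(C)C)c(O[Si](C(C)C)(C(C)C)C(C)C)c1
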